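**Strategy.** The flavone is cut between C2 and C3 of ring C. C2 carries ring B and sits at the acid oxidation level, C3 is the methyl carbon of a ring A acetophenone, and O1 is the ortho phenol oxygen of ring A, so a 2-acetylaryl ester of the ring B acid already holds every atom of ring C. Its base-induced O-to-C acyl shift (step 13) makes the C2–C3 bond as a 1,3-diketone in one operation, and mild acid then closes O1–C2. The precursor is the bis-silylated phloroacetophenone ester of a 4-O-alkylated syringic acid that carries the complete, silyl-protected erythro (7''R,8''S) guaiacylglycerol side chain. The p-coumarate is added last.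

Key step: step 13

Remarks on the chemistry (locants: flavone unprimed, ring B primed, side chain double-primed):
- The erythro (7''R,8''S) side chain is the anti isomer in aldol terms. The boron-mediated syn aldol gives the threo pair, so C8'' is set by the auxiliary and C7'' is then inverted by a Mitsunobu reaction (steps 7 and 8).
- (R)-4-Benzyl-3-(chloroacetyl)oxazolidin-2-one (3) is assumed to be purchasable.
- O9'' carries a triethylsilyl group and O7'' a tert-butyldimethylsilyl group, so that the acid of step 14 frees only the C9'' hydroxyl.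

Step 1
Reactants: 1 syringic acid
Product: 2 benzyl syringate (benzyl 4-hydroxy-3,5-dimethoxybenzoate)
Conditions: BnBr (1.05 equiv), KHCO3, DMF, 40 °C
Reagents that add atoms: benzyl bromide, BrCc1ccccc1
Why: Carboxylate O-alkylation; hydrogencarbonate deprotonates only the acid, so the carboxylate is benzylated and the hindered phenol stays free.

Step 2
Reactants: 2 benzyl syringate; 3 (R)-4-benzyl-3-(chloroacetyl)oxazolidin-2-one
Product: 4 benzyl 4-{2-[(4R)-4-benzyl-2-oxooxazolidin-3-yl]-2-oxoethoxy}-3,5-dimethoxybenzoate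
Conditions: K2CO3, NaI (cat.), acetone, 50 °C
Reagents that add atoms: none
Why: Williamson ether synthesis; the syringate phenoxide should displace the activated α-halide (iodide exchange in the flask) faster than it attacks the imide carbonyl.

Step 3
Reactants: 5 vanillin
Product: 6 3-methoxy-4-(triisopropylsilyloxy)benzaldehyde
Conditions: TIPSCl, imidazole, DMF, rt
Reagents that add atoms: triisopropylsilyl chloride, CC(C)[Si](Cl)(C(C)C)C(C)C
Why: Imidazole-promoted silylation of a phenol; the bulky aryl silyl ether should later withstand borohydride, carbonate in methanol and the amide base.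

Step 4
Reactants: 4 aryloxyacetyl imide; 6 O-silyl vanillin
Product: 8 (4R)-4-benzyl-3-[(2R,3S)-2-(4-benzyloxycarbonyl-2,6-dimethoxyphenoxy)-3-hydroxy-3-(3-methoxy-4-triisopropylsilyloxyphenyl)propanoyl]oxazolidin-2-one (syn adduct; 7''S,8''R), via boron enolate 7 (not isolated)
Conditions: Bu2BOTf, iPr2NEt, CH2Cl2, 0 °C; then 6, −78 → 0 °C; pH 7 buffer, MeOH, H2O2, 0 °C
Reagents that add atoms: none
Why: Evans boron-mediated syn aldol; the Z-enolate reacts through a closed Zimmerman–Traxler chair on the face away from the auxiliary benzyl group, which sets C8'' as R (geometry kept to the end) and C7'' as S, the threo pair.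

Step 5
Reactants: 8 syn aldol adduct
Product: 9 benzyl 4-{[(1S,2S)-1,3-dihydroxy-1-(3-methoxy-4-triisopropylsilyloxyphenyl)propan-2-yl]oxy}-3,5-dimethoxybenzoate (threo diol)
Conditions: NaBH4, THF/H2O (4:1), 0 °C → rt
Reagents that add atoms: none
Why: Chemoselective borohydride reduction of the N-acyl oxazolidinone, which is far more electrophilic than the electron-rich benzoate ester; the auxiliary is released and neither stereocentre is touched.

Step 6
Reactants: 9 threo diol
Product: 10 benzyl 4-{[(1S,2S)-1-hydroxy-1-(3-methoxy-4-triisopropylsilyloxyphenyl)-3-(triethylsilyloxy)propan-2-yl]oxy}-3,5-dimethoxybenzoate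
Conditions: TESCl (1.05 equiv), imidazole, CH2Cl2, −40 °C
Reagents that add atoms: triethylsilyl chloride, CC[Si](Cl)(CC)CC
Why: Selective silylation of the primary hydroxyl over the hindered secondary benzylic one at low temperature.

Step 7
Reactants: 10 threo alcohol
Product: 11 benzyl 4-{[(1R,2S)-1-(chloroacetoxy)-1-(3-methoxy-4-triisopropylsilyloxyphenyl)-3-(triethylsilyloxy)propan-2-yl]oxy}-3,5-dimethoxybenzoate
Conditions: ClCH2CO2H, PPh3, DIAD, toluene, 0 °C → rt
Reagents that add atoms: chloroacetic acid, O=C(O)CCl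
Why: Mitsunobu reaction; chloroacetate displaces the benzylic oxyphosphonium group in an SN2 sense and inverts C7'' from S to R (threo to erythro), the acidic pronucleophile and the two β-oxygens working against ionisation.

Step 8
Reactants: 11 chloroacetate
Product: 12 benzyl 4-{[(1R,2S)-1-hydroxy-1-(3-methoxy-4-triisopropylsilyloxyphenyl)-3-(triethylsilyloxy)propan-2-yl]oxy}-3,5-dimethoxybenzoate (erythro alcohol)
Conditions: K2CO3 (0.2 equiv), MeOH/CH2Cl2, 0 °C
Reagents that add atoms: none
Why: Base-catalysed methanolysis by acyl–oxygen cleavage, which leaves C7'' as set; the chloroacetate should react far faster than the electron-rich benzyl benzoate, the aryl TIPS ether or the primary TES ether.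

Step 9
Reactants: 12 erythro alcohol
Product: 13 benzyl 4-{[(1R,2S)-1-(tert-butyldimethylsilyloxy)-1-(3-methoxy-4-triisopropylsilyloxyphenyl)-3-(triethylsilyloxy)propan-2-yl]oxy}-3,5-dimethoxybenzoate
Conditions: TBSOTf, 2,6-lutidine, CH2Cl2, −78 → 0 °C
Reagents that add atoms: tert-butyldimethylsilyl triflate, CC(C)(C)[Si](C)(C)OS(=O)(=O)C(F)(F)F
Why: Silylation of a hindered secondary alcohol with a silyl triflate and a non-nucleophilic base.

Step 10
Reactants: 13 benzyl ester
Product: 14 4-{[(1R,2S)-1-(tert-butyldimethylsilyloxy)-1-(3-methoxy-4-triisopropylsilyloxyphenyl)-3-(triethylsilyloxy)propan-2-yl]oxy}-3,5-dimethoxybenzoic acid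
Conditions: H2 (1 atm), 10% Pd/C, EtOAc, rt
Reagents that add atoms: none
Why: Hydrogenolysis of a benzyl ester; in ethyl acetate the silyl ethers should be inert and the benzylic silyl ether should be cleaved far more slowly than the ester.

Step 11
Reactants: 15 2,4,6-trihydroxyacetophenone
Product: 16 1-[2,4-bis(tert-butyldimethylsilyloxy)-6-hydroxyphenyl]ethanone
Conditions: TBSCl (2.1 equiv), imidazole, DMF, 0 °C → rt
Reagents that add atoms: tert-butyldimethylsilyl chloride, CC(C)(C)[Si](C)(C)Cl
Why: Phenol silylation that should stop at two groups, because the last hydroxyl is held in a hydrogen bond to the acetyl carbonyl and is the least nucleophilic.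

Step 12
Reactants: 14 ring B acid; 16 ring A acetophenone
Product: 17 2-acetyl-3,5-bis(tert-butyldimethylsilyloxy)phenyl 4-{[(1R,2S)-1-(tert-butyldimethylsilyloxy)-1-(3-methoxy-4-triisopropylsilyloxyphenyl)-3-(triethylsilyloxy)propan-2-yl]oxy}-3,5-dimethoxybenzoate
Conditions: DCC, DMAP (cat.), CH2Cl2, 0 °C → rt
Reagents that add atoms: none
Why: Steglich esterification; the acylpyridinium ion formed from the O-acylisourea acylates the chelated phenol, the only free hydroxyl present.

Step 13
Reactants: 17 2-acetylaryl ester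
Product: 18 1-[2,4-bis(tert-butyldimethylsilyloxy)-6-hydroxyphenyl]-3-(4-{[(1R,2S)-1-(tert-butyldimethylsilyloxy)-1-(3-methoxy-4-triisopropylsilyloxyphenyl)-3-(triethylsilyloxy)propan-2-yl]oxy}-3,5-dimethoxyphenyl)propane-1,3-dione
Conditions: LiN(SiMe3)2 (3.2 equiv), THF, −78 → −20 °C; then AcOH
Reagents that add atoms: none
Why: LiN(SiMe3)2 removes a proton from the acetyl methyl group, and the lithium enolate adds to the ester carbonyl held next to it on ring A through a six-membered cyclic alkoxide, which collapses with loss of the ring A phenoxide to give the C2–C3 bond; further base deprotonates the diketone at once, which makes the transfer irreversible until the acid quench. This is the Baker–Venkataraman rearrangement, an intramolecular Claisen-type O-to-C acyl transfer of 2-aroyloxyacetophenones. No ring is closed in this step (the cyclic alkoxide is transient and ring C is closed in step 14) and no stereocentre is formed. The step needs enolisation at one site and acylation within the molecule rather than between molecules: the acetyl methyl is the only carbon acid in 17, since C8'' bears an aryloxy group but no carbonyl and O7'' and O9'' are silyl ethers, and the ortho tether should make acyl transfer faster than any bimolecular Claisen reaction or ester cleavage at low temperature. The hindered, non-nucleophilic base and the silyl ethers on all five hydroxyls should leave C7'' and C8'' untouched.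

Step 14
Reactants: 18 1,3-diketone
Product: 20 5,7-bis(tert-butyldimethylsilyloxy)-2-(4-{[(1R,2S)-1-(tert-butyldimethylsilyloxy)-3-hydroxy-1-(3-methoxy-4-triisopropylsilyloxyphenyl)propan-2-yl]oxy}-3,5-dimethoxyphenyl)-4H-chromen-4-one, via TES-protected flavone 19 (not isolated)
Conditions: p-TsOH·H2O (0.2 equiv), CH2Cl2, rt; then MeOH, 0 °C
Reagents that add atoms: none
Why: Acid-catalysed cyclodehydration, in which the ring A phenol adds to the C2 carbonyl (6-exo-trig) and the hemiketal loses water to the aromatic pyranone; methanol then removes the labile primary TES ether under the same acid, while the aryl silyl ethers, the secondary TBS ether and the non-phenolic benzylic centre should persist.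

Step 15
Reactants: 21 p-coumaric acid
Product: 23 (E)-3-[4-(tert-butyldimethylsilyloxy)phenyl]prop-2-enoic acid, via bis-silyl derivative 22 (not isolated)
Conditions: TBSCl (2.4 equiv), imidazole, DMF, rt; then AcOH/THF/H2O, rt
Reagents that add atoms: tert-butyldimethylsilyl chloride, CC(C)(C)[Si](C)(C)Cl
Why: Exhaustive silylation followed by selective hydrolysis of the silyl ester, which is far more labile than the aryl silyl ether.

Step 16
Reactants: 20 flavone alcohol; 23 O-silyl p-coumaric acid
Product: 24 (2S,3R)-3-(tert-butyldimethylsilyloxy)-2-{4-[5,7-bis(tert-butyldimethylsilyloxy)-4-oxo-4H-chromen-2-yl]-2,6-dimethoxyphenoxy}-3-(3-methoxy-4-triisopropylsilyloxyphenyl)propyl (E)-3-[4-(tert-butyldimethylsilyloxy)phenyl]prop-2-enoate (fully silylated target; 7''R,8''S)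
Conditions: DCC, DMAP (cat.), CH2Cl2, 0 °C → rt
Reagents that add atoms: none
Why: Steglich esterification of the only free hydroxyl, the primary C9'' alcohol.

Step 17
Reactants: 24 fully silylated target
Product: 25 target, (2S,3R)-2-[4-(5,7-dihydroxy-4-oxo-4H-chromen-2-yl)-2,6-dimethoxyphenoxy]-3-hydroxy-3-(4-hydroxy-3-methoxyphenyl)propyl (E)-3-(4-hydroxyphenyl)prop-2-enoate (7''R,8''S)
Conditions: HF·pyridine, pyridine, THF, 0 °C → rt
Reagents that add atoms: none
Why: Fluoride-mediated cleavage of all five Si–O bonds under weakly acidic conditions, in which no alkoxide forms, so the C9'' ester should neither migrate to O7'' nor hydrolyse and C7'' should keep its configuration.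

**Compound list**

1 | syringic acid | COc1cc(C(=O)O)cc(OC)c1O | starting material
2 | benzyl 4-hydroxy-3,5-dimethoxybenzoate | COc1cc(C(=O)OCc2ccccc2)cc(OC)c1O | intermediate
3 | (R)-4-benzyl-3-(chloroacetyl)oxazolidin-2-one | O=C(CCl)N1C(=O)OC[C@H]1Cc1ccccc1 | starting material
4 | benzyl 4-{2-[(4R)-4-benzyl-2-oxooxazolidin-3-yl]-2-oxoethoxy}-3,5-dimethoxybenzoate | COc1cc(C(=O)OCc2ccccc2)cc(OC)c1OCC(=O)N1C(=O)OC[C@H]1Cc1ccccc1 | intermediate
5 | vanillin | COc1cc(C=O)ccc1O | starting material
6 | 3-methoxy-4-(triisopropylsilyloxy)benzaldehyde | COc1cc(C=O)ccc1O[Si](C(C)C)(C(C)C)C(C)C | intermediate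
7 | (Z)-dibutylboron enolate of 4 | CCCCB(CCCC)O/C(=C\Oc1c(OC)cc(C(=O)OCc2ccccc2)cc1OC)N1C(=O)OC[C@H]1Cc1ccccc1 | intermediate (not isolated)
8 | (4R)-4-benzyl-3-[(2R,3S)-2-(4-benzyloxycarbonyl-2,6-dimethoxyphenoxy)-3-hydroxy-3-(3-methoxy-4-triisopropylsilyloxyphenyl)propanoyl]oxazolidin-2-one | O=C([C@H](Oc1c(OC)cc(C(=O)OCc2ccccc2)cc1OC)[C@@H](O)c1ccc(O[Si](C(C)C)(C(C)C)C(C)C)c(OC)c1)N1C(=O)OC[C@H]1Cc1ccccc1 | intermediate
9 | benzyl 4-{[(1S,2S)-1,3-dihydroxy-1-(3-methoxy-4-triisopropylsilyloxyphenyl)propan-2-yl]oxy}-3,5-dimethoxybenzoate (threo) | OC[C@H](Oc1c(OC)cc(C(=O)OCc2ccccc2)cc1OC)[C@@H](O)c1ccc(O[Si](C(C)C)(C(C)C)C(C)C)c(OC)c1 | intermediate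
10 | benzyl 4-{[(1S,2S)-1-hydroxy-1-(3-methoxy-4-triisopropylsilyloxyphenyl)-3-(triethylsilyloxy)propan-2-yl]oxy}-3,5-dimethoxybenzoate | CC[Si](CC)(CC)OC[C@H](Oc1c(OC)cc(C(=O)OCc2ccccc2)cc1OC)[C@@H](O)c1ccc(O[Si](C(C)C)(C(C)C)C(C)C)c(OC)c1 | intermediate
11 | benzyl 4-{[(1R,2S)-1-(chloroacetoxy)-1-(3-methoxy-4-triisopropylsilyloxyphenyl)-3-(triethylsilyloxy)propan-2-yl]oxy}-3,5-dimethoxybenzoate | CC[Si](CC)(CC)OC[C@H](Oc1c(OC)cc(C(=O)OCc2ccccc2)cc1OC)[C@H](OC(=O)CCl)c1ccc(O[Si](C(C)C)(C(C)C)C(C)C)c(OC)c1 | intermediate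
12 | benzyl 4-{[(1R,2S)-1-hydroxy-1-(3-methoxy-4-triisopropylsilyloxyphenyl)-3-(triethylsilyloxy)propan-2-yl]oxy}-3,5-dimethoxybenzoate (erythro) | CC[Si](CC)(CC)OC[C@H](Oc1c(OC)cc(C(=O)OCc2ccccc2)cc1OC)[C@H](O)c1ccc(O[Si](C(C)C)(C(C)C)C(C)C)c(OC)c1 | intermediate
13 | benzyl 4-{[(1R,2S)-1-(tert-butyldimethylsilyloxy)-1-(3-methoxy-4-triisopropylsilyloxyphenyl)-3-(triethylsilyloxy)propan-2-yl]oxy}-3,5-dimethoxybenzoate | COc1cc([C@@H](O[Si](C)(C)C(C)(C)C)[C@H](CO[Si](CC)(CC)CC)Oc2c(OC)cc(C(=O)OCc3ccccc3)cc2OC)ccc1O[Si](C(C)C)(C(C)C)C(C)C | intermediate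
14 | 4-{[(1R,2S)-1-(tert-butyldimethylsilyloxy)-1-(3-methoxy-4-triisopropylsilyloxyphenyl)-3-(triethylsilyloxy)propan-2-yl]oxy}-3,5-dimethoxybenzoic acid | COc1cc([C@@H](O[Si](C)(C)C(C)(C)C)[C@H](CO[Si](CC)(CC)CC)Oc2c(OC)cc(C(=O)O)cc2OC)ccc1O[Si](C(C)C)(C(C)C)C(C)C | intermediate
15 | 2,4,6-trihydroxyacetophenone | CC(=O)c1c(O)cc(O)cc1O | starting material
16 | 1-[2,4-bis(tert-butyldimethylsilyloxy)-6-hydroxyphenyl]ethanone | CC(=O)c1c(O)cc(O[Si](C)(C)C(C)(C)C)cc1O[Si](C)(C)C(C)(C)C | intermediate
17 | 2-acetyl-3,5-bis(tert-butyldimethylsilyloxy)phenyl ester of 14 | COc1cc([C@@H](O[Si](C)(C)C(C)(C)C)[C@H](CO[Si](CC)(CC)CC)Oc2c(OC)cc(C(=O)Oc3cc(O[Si](C)(C)C(C)(C)C)cc(O[Si](C)(C)C(C)(C)C)c3C(C)=O)cc2OC)ccc1O[Si](C(C)C)(C(C)C)C(C)C | intermediate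
18 | 1-(ring A)-3-(ring B)propane-1,3-dione with free 2-hydroxyl on ring A and the silylated (7''R,8''S) side chain | COc1cc([C@@H](O[Si](C)(C)C(C)(C)C)[C@H](CO[Si](CC)(CC)CC)Oc2c(OC)cc(C(=O)CC(=O)c3c(O)cc(O[Si](C)(C)C(C)(C)C)cc3O[Si](C)(C)C(C)(C)C)cc2OC)ccc1O[Si](C(C)C)(C(C)C)C(C)C | intermediate
19 | 5,7-bis(tert-butyldimethylsilyloxy)flavone with 7''-O-TBS, 9''-O-TES and 4''-O-TIPS side chain | COc1cc([C@@H](O[Si](C)(C)C(C)(C)C)[C@H](CO[Si](CC)(CC)CC)Oc2c(OC)cc(-c3cc(=O)c4c(O[Si](C)(C)C(C)(C)C)cc(O[Si](C)(C)C(C)(C)C)cc4o3)cc2OC)ccc1O[Si](C(C)C)(C(C)C)C(C)C | intermediate (not isolated)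
20 | 5,7-bis(tert-butyldimethylsilyloxy)flavone with 7''-O-TBS, free 9''-OH and 4''-O-TIPS side chain | COc1cc([C@@H](O[Si](C)(C)C(C)(C)C)[C@H](CO)Oc2c(OC)cc(-c3cc(=O)c4c(O[Si](C)(C)C(C)(C)C)cc(O[Si](C)(C)C(C)(C)C)cc4o3)cc2OC)ccc1O[Si](C(C)C)(C(C)C)C(C)C | intermediate
21 | p-coumaric acid | O=C(O)/C=C/c1ccc(O)cc1 | starting material
22 | tert-butyldimethylsilyl (E)-3-[4-(tert-butyldimethylsilyloxy)phenyl]prop-2-enoate | CC(C)(C)[Si](C)(C)OC(=O)/C=C/c1ccc(O[Si](C)(C)C(C)(C)C)cc1 | intermediate (not isolated)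
23 | (E)-3-[4-(tert-butyldimethylsilyloxy)phenyl]prop-2-enoic acid | O=C(O)/C=C/c1ccc(O[Si](C)(C)C(C)(C)C)cc1 | intermediate
24 | fully silylated target (9''-O-coumarate of 20) | COc1cc([C@@H](O[Si](C)(C)C(C)(C)C)[C@H](COC(=O)/C=C/c2ccc(O[Si](C)(C)C(C)(C)C)cc2)Oc2c(OC)cc(-c3cc(=O)c4c(O[Si](C)(C)C(C)(C)C)cc(O[Si](C)(C)C(C)(C)C)cc4o3)cc2OC)ccc1O[Si](C(C)C)(C(C)C)C(C)C | intermediate
25 | CNP0264527.1 | COc1cc([C@@H](O)[C@H](COC(=O)/C=C/c2ccc(O)cc2)Oc2c(OC)cc(-c3cc(=O)c4c(O)cc(O)cc4o3)cc2OC)ccc1O | target

**Step count.** Total: 17 steps. Longest linear sequence: 14 steps (1, 2, 4 to 10, 12, 13, 14, 16, 17).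

**Steps most likely to fail**

Step 7. The electron-rich benzylic oxyphosphonium intermediate may ionise, which would erode the stereospecificity at C7'', or it may lose a proton to give the enol ether instead of being displaced. The fallback replaces substitution by oxidation and reduction. It sets out from 10: Dess–Martin periodinane (NaHCO3, CH2Cl2, 0 °C) should give the C7'' ketone F1 under neutral conditions that keep C8''. Zn(BH4)2 in Et2O at −30 °C should then reduce it under chelation control, with zinc bridging the ketone and aryloxy oxygens and hydride entering past C8''–H, to the erythro alcohol. The fallback comes back to the route at 12; any threo alcohol formed is 10 and can be put through again.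

Step 13. The amide base or traces of hydroxide may cleave the aryl ester and return ring A as its phenol, or the twisted, doubly ortho-substituted acetyl group may enolise too slowly for complete transfer. The fallback forms the same C2–C3 bond by intermolecular Claisen-type C-acylation. It sets out from 14: 1-chloro-N,N,2-trimethylprop-1-en-1-amine (CH2Cl2, 0 °C) should give the acid chloride F2 without acid. F2 is added to the dilithium salt of 16 (LiN(SiMe3)2, THF, −78 °C), where any O-acylated material is 17 and rearranges in the same flask. After an AcOH quench the fallback comes back to the route at 18.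

Step 14. The acid needed to dehydrate the hemiketal may strip the ring A silyl ethers, or the reaction may stall at the hemiketal; a free 7-hydroxyl would then compete in the carbodiimide acylation of step 16. The fallback gives up ring A protection and activates the alcohol instead of the acid. It sets out from 18: CSA in MeOH/CH2Cl2 (rt), then K2CO3 in MeOH (0 °C), should give the ring A free flavone alcohol F3, in which the secondary TBS and the guaiacyl TIPS ethers remain. Mitsunobu esterification of F3 with 23 (PPh3, DIAD, THF, 0 °C) activates the primary C9'' alcohol, and the carboxylic acid, the most acidic pronucleophile present, should be the one alkylated, giving the coumarate F4. HF·pyridine as in step 17 then brings the fallback back to the route at 25.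

**Further compounds**

F1 | step 7 | benzyl 3,5-dimethoxy-4-{[(2S)-1-(3-methoxy-4-triisopropylsilyloxyphenyl)-1-oxo-3-(triethylsilyloxy)propan-2-yl]oxy}benzoate | CC[Si](CC)(CC)OC[C@H](Oc1c(OC)cc(C(=O)OCc2ccccc2)cc1OC)C(=O)c1ccc(O[Si](C(C)C)(C(C)C)C(C)C)c(OC)c1
F2 | step 13 | 4-{[(1R,2S)-1-(tert-butyldimethylsilyloxy)-1-(3-methoxy-4-triisopropylsilyloxyphenyl)-3-(triethylsilyloxy)propan-2-yl]oxy}-3,5-dimethoxybenzoyl chloride | COc1cc([C@@H](O[Si](C)(C)C(C)(C)C)[C@H](CO[Si](CC)(CC)CC)Oc2c(OC)cc(C(=O)Cl)cc2OC)ccc1O[Si](C(C)C)(C(C)C)C(C)C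
F3 | step 14 | 5,7-dihydroxyflavone with 7''-O-TBS, free 9''-OH and 4''-O-TIPS side chain (7''R,8''S) | COc1cc([C@@H](O[Si](C)(C)C(C)(C)C)[C@H](CO)Oc2c(OC)cc(-c3cc(=O)c4c(O)cc(O)cc4o3)cc2OC)ccc1O[Si](C(C)C)(C(C)C)C(C)C
F4 | step 14 | 9''-O-[(E)-4-(tert-butyldimethylsilyloxy)cinnamoyl] ester of F3 | COc1cc([C@@H](O[Si](C)(C)C(C)(C)C)[C@H](COC(=O)/C=C/c2ccc(O[Si](C)(C)C(C)(C)C)cc2)Oc2c(OC)cc(-c3cc(=O)c4c(O)cc(O)cc4o3)cc2OC)ccc1O[Si](C(C)C)(C(C)C)C(C)C
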